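The earlier runs and the new flask were generated by integration for substances that don't exist; the scatter is artificial.

Which step here is slow I cannot tell, since no rate is given for any exchange, so I count turnovers first.

| flask | starting complex | incoming ligand | leaving ligand | remark | time |
|---|---|---|---|---|---|
| zeta | 0.068 M | 0.044 M | 0.068 M | run made earlier |  |
| theta | 0.068 M | 0.19 M | 0.068 M | run made earlier |  |
| north-east | 0.068 M | 0.0680 M | 0.0680 M |  | 3.0 min |
| south-east | 0.068 M | 0.272 M | 0.0680 M |  | 3.0 min |

| run | time / min | complex with one exchanged / % |
|---|---|---|
| zeta | 0.833 | 18 |
| zeta | 1.50 | 13 |
| zeta | 2.50 | 11 |
| zeta | 3.00 | 11 |
| theta | 0.250 | 26 |
| theta | 0.500 | 16 |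
| theta | 1.33 | 7 |
| theta | 3.00 | 9 |

(each reading ± 2 percentage points)

- what was read earlier has a scatter of 2 percentage points, one standard deviation
- a reading or a percentage of complex with one exchanged counts all its forms, free or not

- which of these holds the largest part of the starting complex at the end of north-east (starting complex / complex with one exchanged / complex with two exchanged / complex with three exchanged)
- which of these holds the largest part of the starting complex at the end of south-east (starting complex / complex with one exchanged / complex with two exchanged / complex with three exchanged)
- final complex with one exchanged in north-east, as a percentage of the starting complex charged

I carry the exchange budget, the incoming ligand charged per starting complex charged: 1.00 in north-east and 4.00 in south-east. Each exchange spends one incoming ligand. Full exchange needs 3 per complex, so incoming ligand is the limiting reagent of full exchange in north-east, while south-east has enough.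

I build north-east up one step at a time. With the first exchange running by itself, starting complex and incoming ligand fall together from equal charges:

c(starting complex) = c(incoming ligand)

Adding the second exchange, each complex with two exchanged has spent one ligand more than the starting complex it used:

c(starting complex) = c(incoming ligand) + c(complex with two exchanged)

Adding the third, each complex with three exchanged has spent two more:

c(starting complex) = c(incoming ligand) + c(complex with two exchanged) + 2 c(complex with three exchanged)

So in north-east, as long as these exchanges are what spends incoming ligand, starting complex stands at or above both of those forms. Complex with one exchanged drops out of the line, so I read it instead. Zeta and theta match north-east in starting complex, leaving ligand and time, and their budgets bracket it. Their end readings, 11% and 9%, give me 10.0%, with a scatter of 2 percentage points on each. Starting complex below that would put the four forms under 35.0% of the charge, so I commit to starting complex. In south-east the count excludes nothing, and I take complex with three exchanged on weak grounds.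

The forecast says starting complex, complex with three exchanged and 12%, which is above my mean. It rests on fits and reads the runs as “later exchanges are favoured over the first”.

The flasks give starting complex in north-east, ahead of the other asked forms at 36.1%, complex with three exchanged in south-east at 36.1%, and 10.2% for n. The forecast's calls hold.

    starting complex + incoming ligand ⇌ leaving ligand + complex with one exchanged (K = 1.89, k = 0.987 L mol⁻¹ s⁻¹)
    complex with one exchanged + incoming ligand ⇌ leaving ligand + complex with two exchanged (K = 6.30, k = 0.684 L mol⁻¹ s⁻¹)
    complex with two exchanged + incoming ligand ⇌ leaving ligand + complex with three exchanged (K = 1.10, k = 2.18 L mol⁻¹ s⁻¹)
    leaving ligand → by-product carried off (k = 0.00272 s⁻¹)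
    leaving ligand + complex with one exchanged → side product (k = 0.168 L mol⁻¹ s⁻¹)
    crystals ⇌ complex with one exchanged, rate k6*(cs6 - [complex with one exchanged]) while solid is left; crystals form when [complex with one exchanged] > cs6 (solubility = 47.0 mM, k = 0.321 s⁻¹)

North-east has not come to rest at 3.0 min. At 30.0 min its complex with one exchanged is down to 6.46%, starting complex to 16.8%, and side product up from 36.7% to 63.2%. The budget line still holds, giving 16.8% against 16.8%.

In a neighbour of north-east, the same flask but charged with 0.27 M of leaving ligand, the budget is still 1.00, so starting complex must stand at or above complex with two exchanged. The flask gives 31.1% against 4.28%, and the line gives 31.1%.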